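**Retrosynthetic overview**

- The last step makes the C1–C7 bond (seven-membered ring), the C6–H bond and the C10–O bond in one cationic cascade: 1,7-cyclization, 1,2-hydride shift from C10 to C6, then capture of the C10 cation by the carbonyl of the salicylate already on C5. This copies the cyclization, hydride shift and oxygen quench of the presumed biosynthesis.
- The cascade substrate is a tetrasubstituted cyclopentene carrying a linalool-type tertiary allylic alcohol side chain (C1–C5), built on a cyclopentene carbaldehyde by catalytic asymmetric allylboration (sets C5), Wacker oxidation, vinyl Grignard addition and acylation.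
- The cyclopentene carbaldehyde, which already holds the C6–C10 bond and the one pre-set ring stereocenter (C10–H), comes from (S)-limonene by hydrogenation, ozonolysis and aldol re-closure.
- Ring order: five-membered ring first (re-closure of the cleaved limonene ring), seven-membered ring last (cascade). C7, C6 and C10 are all relayed from the limonene stereocenter; C5 comes from the catalyst.

Assumption: (S)-(−)-limonene of high ee, allylboronic acid pinacol ester and 2,2-dimethyl-4H-1,3-benzodioxin-4-one are bought; the ee of the route equals that of the limonene.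
Labels: C1–C15 follow the farnesyl chain (C1 = ring CH2 on the quaternary carbon C7; C2=C3 = ring alkene; C5 = ester carbon; C6 = ring-fusion CH; C10 = carbinol carbon).

**Route**

Step 1
Reactants: 1 (S)-(−)-limonene
Product: 2 (4S)-1-methyl-4-(propan-2-yl)cyclohex-1-ene [(S)-p-menth-1-ene]
Conditions: H2 (1 atm), RhCl(PPh3)3 (1 mol %), benzene/EtOH 1:1, rt
Reagents that add atoms: none
Why: Chemoselective rhodium–phosphine homogeneous hydrogenation reduces the unhindered 1,1-disubstituted isopropenyl alkene much faster than the trisubstituted ring alkene, and the stereocenter is not involved.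

Step 2
Reactants: 2 (S)-p-menth-1-ene
Product: 4 (3S)-6-oxo-3-(propan-2-yl)heptanal, via secondary ozonide 3 (not isolated)
Conditions: O3, CH2Cl2, −78 °C; then Me2S, −78 °C → rt
Reagents that add atoms: ozone, [O-][O+]=O
Why: Ozonolysis with reductive work-up cleaves the only alkene to the keto aldehyde; the stereocenter is β to the aldehyde and cannot epimerize.

Step 3
Reactants: 4 (3S)-6-oxo-3-(propan-2-yl)heptanal
Product: 5 (5R)-2-methyl-5-(propan-2-yl)cyclopent-1-ene-1-carbaldehyde
Conditions: piperidine (0.2 equiv), AcOH (0.2 equiv), benzene, reflux (Dean–Stark)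
Reagents that add atoms: none
Why: Enamine-mediated intramolecular aldol condensation lets the aldehyde α-carbon attack the methyl ketone and dehydrate to the tetrasubstituted cyclopentene enal (net six-to-five re-closure of the limonene ring); the stereocenter sits on the α'-carbon and is not enolizable.

Step 4
Reactants: 5 (5R)-2-methyl-5-(propan-2-yl)cyclopent-1-ene-1-carbaldehyde; 6 allylboronic acid pinacol ester
Product: 8 (1S)-1-[(5R)-2-methyl-5-(propan-2-yl)cyclopent-1-en-1-yl]but-3-en-1-ol, via pinacol borate ester 7 (not isolated)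
Conditions: 6 (1.3 equiv), (S)-3,3′-bis(2,4,6-triisopropylphenyl)-1,1′-binaphthyl-2,2′-diyl hydrogen phosphate [(S)-TRIP] (5 mol %), toluene, −30 °C; then aq NaHCO3
Reagents that add atoms: none
Why: Chiral-phosphoric-acid-catalysed allylboration through a closed six-membered chair transition state; (S)-TRIP directs si-face attack and sets the (S)-carbinol C5, with little bias from the remote ring stereocenter.

Step 5
Reactants: 8 (1S)-1-[(5R)-2-methyl-5-(propan-2-yl)cyclopent-1-en-1-yl]but-3-en-1-ol
Product: 9 (4S)-4-hydroxy-4-[(5R)-2-methyl-5-(propan-2-yl)cyclopent-1-en-1-yl]butan-2-one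
Conditions: PdCl2 (10 mol %), CuCl (0.3 equiv), O2 (1 atm), DMF/H2O 7:1, rt
Reagents that add atoms: water, O (its oxygen becomes the ketone oxygen); dioxygen, O=O (terminal oxidant that returns the water)
Why: Tsuji–Wacker oxidation converts the terminal alkene to the methyl ketone by Markovnikov oxypalladation while the tetrasubstituted ring alkene is inert; C5 is untouched.

Step 6
Reactants: 9 (4S)-4-hydroxy-4-[(5R)-2-methyl-5-(propan-2-yl)cyclopent-1-en-1-yl]butan-2-one; 10 vinylmagnesium bromide
Product: 11 (3RS,5S)-3-methyl-5-[(5R)-2-methyl-5-(propan-2-yl)cyclopent-1-en-1-yl]pent-1-ene-3,5-diol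
Conditions: 10 (3 equiv), THF, −78 → 0 °C; then aq NH4Cl
Reagents that add atoms: none
Why: Grignard 1,2-addition of vinyl to the methyl ketone gives the linalool-type tertiary allylic alcohol; C3 forms as both epimers, which does not matter because C3 becomes sp2 in step 8.

Step 7
Reactants: 11 (3RS,5S)-3-methyl-5-[(5R)-2-methyl-5-(propan-2-yl)cyclopent-1-en-1-yl]pent-1-ene-3,5-diol; 12 2,2-dimethyl-4H-1,3-benzodioxin-4-one
Product: 13 (1S,3RS)-3-hydroxy-3-methyl-1-[(5R)-2-methyl-5-(propan-2-yl)cyclopent-1-en-1-yl]pent-4-en-1-yl 2-hydroxybenzoate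
Conditions: 12 (2 equiv), hν (300 nm), CH2Cl2, rt
Reagents that add atoms: none
Why: Photochemical acyl transfer: irradiation opens the benzodioxinone to a quinoketene (losing acetone) that the secondary hydroxyl traps much faster than the hindered tertiary one, giving the free salicylate without base or protecting group; no stereocenter is touched.

Step 8
Reactants: 13 (1S,3RS)-3-hydroxy-3-methyl-1-[(5R)-2-methyl-5-(propan-2-yl)cyclopent-1-en-1-yl]pent-4-en-1-yl 2-hydroxybenzoate
Product: 16 (3R,3aS,4S,8aR)-3-hydroxy-6,8a-dimethyl-3-(propan-2-yl)-1,2,3,3a,4,5,8,8a-octahydroazulen-4-yl 2-hydroxybenzoate (target), via allyl cation 14 (not isolated), via dioxanylium ion 15 (not isolated)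
Conditions: TsOH·H2O (10 mol %), (CF3)2CHOH/CH2Cl2 1:4, 0.005 M, −20 → 0 °C; then aq NaHCO3
Reagents that add atoms: none
Why: Proposed new method: acid ionizes either C3 epimer to the same linalyl-type allyl cation, whose C1 terminus closes 7-endo onto C7 of the tetrasubstituted cyclopentene on the face anti to the C10 isopropyl group (the face on which allylic strain also places the C4 tether of the (S)-ester), the C10 hydrogen on that same face then shifts to the C6 cation (fixing the trans ring fusion), and the new C10 cation is captured from the opposite face by the ester carbonyl held on C5 to give a six-membered acyloxonium ion that the liberated water hydrolyses to the tertiary alcohol and the secondary salicylate, so C7, C6 and C10 all derive from the limonene stereocenter; the closest known reaction types are acid-induced 7-endo cation–olefin cyclizations of related 2-methylcyclopentenes to daucene, 1,2-hydride shifts between tertiary cations, and neighbouring-group capture of carbocations by esters as dioxanylium ions (Prévost–Woodward chemistry).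

**Compound list**

1 | (S)-(−)-limonene, (4S)-1-methyl-4-(prop-1-en-2-yl)cyclohex-1-ene | CC1=CC[C@H](CC1)C(C)=C | starting material
2 | (4S)-1-methyl-4-(propan-2-yl)cyclohex-1-ene | CC1=CC[C@H](CC1)C(C)C | intermediate
3 | secondary ozonide of 2, (4S)-1-methyl-4-(propan-2-yl)-7,8,9-trioxabicyclo[4.2.1]nonane (both orientations of the peroxide bridge) | CC12CC[C@H](C(C)C)CC(OO1)O2 | intermediate
4 | (3S)-6-oxo-3-(propan-2-yl)heptanal | O=CC[C@H](CCC(C)=O)C(C)C | intermediate
5 | (5R)-2-methyl-5-(propan-2-yl)cyclopent-1-ene-1-carbaldehyde | O=CC1=C(C)CC[C@@H]1C(C)C | intermediate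
6 | allylboronic acid pinacol ester, 4,4,5,5-tetramethyl-2-(prop-2-en-1-yl)-1,3,2-dioxaborolane | C=CCB1OC(C)(C)C(C)(C)O1 | starting material
7 | pinacol borate ester of 8 (O–B(pin) on the carbinol oxygen) | C=CC[C@H](OB1OC(C)(C)C(C)(C)O1)C1=C(C)CC[C@@H]1C(C)C | intermediate
8 | (1S)-1-[(5R)-2-methyl-5-(propan-2-yl)cyclopent-1-en-1-yl]but-3-en-1-ol | C=CC[C@H](O)C1=C(C)CC[C@@H]1C(C)C | intermediate
9 | (4S)-4-hydroxy-4-[(5R)-2-methyl-5-(propan-2-yl)cyclopent-1-en-1-yl]butan-2-one | CC(=O)C[C@H](O)C1=C(C)CC[C@@H]1C(C)C | intermediate
10 | vinylmagnesium bromide | C=C[Mg]Br | starting material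
11 | (3RS,5S)-3-methyl-5-[(5R)-2-methyl-5-(propan-2-yl)cyclopent-1-en-1-yl]pent-1-ene-3,5-diol | C=CC(C)(O)C[C@H](O)C1=C(C)CC[C@@H]1C(C)C | intermediate
12 | 2,2-dimethyl-4H-1,3-benzodioxin-4-one | CC1(C)OC(=O)c2ccccc2O1 | starting material
13 | (1S,3RS)-3-hydroxy-3-methyl-1-[(5R)-2-methyl-5-(propan-2-yl)cyclopent-1-en-1-yl]pent-4-en-1-yl 2-hydroxybenzoate | C=CC(C)(O)C[C@H](OC(=O)c1ccccc1O)C1=C(C)CC[C@@H]1C(C)C | intermediate
14 | allyl cation from 13 (C3–OH lost; drawn as the tertiary resonance form) | C=C[C+](C)C[C@H](OC(=O)c1ccccc1O)C1=C(C)CC[C@@H]1C(C)C | intermediate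
15 | 2-(2-hydroxyphenyl)-1,3-dioxan-2-ylium ion bridging the C5 and C10 oxygens of the trans-fused bicycle | CC1=CC[C@@]2(C)CC[C@@](O3)(C(C)C)[C@@H]2[C@@H](O[C+]3c2ccccc2O)C1 | intermediate
16 | (3R,3aS,4S,8aR)-3-hydroxy-6,8a-dimethyl-3-(propan-2-yl)-1,2,3,3a,4,5,8,8a-octahydroazulen-4-yl 2-hydroxybenzoate | CC1=CC[C@@]2(C)CC[C@@](O)(C(C)C)[C@@H]2[C@@H](OC(=O)c2ccccc2O)C1 | target

**Step count and risks**

Total step count: 8. Longest linear sequence: 8 steps (1 → 16; the route is fully linear).

Most likely to fail, in this order:

Step 8 (cascade). This step is untested. Possible failure modes are 6-exo (spiro) closure at C6, participation of the ester at the C6 cation (a five-membered acyloxonium ion) before the hydride shift, elimination to dienes, ionization of the allylic salicylate, and weak trapping by the hydrogen-bonded carbonyl. The fallback sets out from diol 11 and separates ring formation from the ester. Boc2O, DMAP (cat.) and Et3N in CH2Cl2 convert the secondary hydroxyl into the tert-butyl carbonate F1. TsOH·H2O in (CF3)2CHOH/CH2Cl2 (or BF3·OEt2, CH2Cl2, −78 °C) then runs the same cyclization and hydride shift, but the C10 cation is trapped irreversibly by the carbonate carbonyl with loss of 2-methylpropene. This gives the neutral cyclic carbonate F2, which can be purified from regio- and stereoisomers. K2CO3 in MeOH/H2O gives the diol F3, and photo-acylation of its secondary hydroxyl with 12 (conditions of step 7) returns to the route at 16.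

Step 5 (Wacker oxidation). The acidic palladium/copper medium may ionize or transpose the cyclopentenyl carbinol, or give some aldehyde regioisomer. The fallback sets out from enal 5. (S)-TRIP-catalysed methallylboration with 2-methylallylboronic acid pinacol ester gives the 1,1-disubstituted homoallylic alcohol F4. OsO4 (2 mol %), NaIO4 and 2,6-lutidine in dioxane/H2O then cleave the unhindered 1,1-disubstituted alkene (the tetrasubstituted ring alkene is osmylated far more slowly) to ketol 9, where the route is rejoined.

Step 7 (photo-acylation). The hindered secondary hydroxyl may react slowly or not selectively over the tertiary one, and the product is itself a chromophore. The fallback sets out from diol 11. O-Acetylsalicyloyl chloride, pyridine and DMAP (cat.) in CH2Cl2 acylate only the secondary hydroxyl to give the acetyl-protected ester F5. The cascade of step 8 then gives the O-acetyl derivative F6, and NH3 in MeOH at 0 °C removes the aryl acetate and returns to 16.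

Further compounds
F1 | step 8 | tert-butyl (1S,3RS)-3-hydroxy-3-methyl-1-[(5R)-2-methyl-5-(propan-2-yl)cyclopent-1-en-1-yl]pent-4-en-1-yl carbonate | C=CC(C)(O)C[C@H](OC(=O)OC(C)(C)C)C1=C(C)CC[C@@H]1C(C)C
F2 | step 8 | cyclic carbonate of F3 across its two hydroxyls (six-membered 1,3-dioxan-2-one on the trans-fused bicycle) | CC1=CC[C@@]2(C)CC[C@@](O3)(C(C)C)[C@@H]2[C@@H](OC3=O)C1
F3 | step 8 | (3R,3aS,4S,8aR)-6,8a-dimethyl-3-(propan-2-yl)-1,2,3,3a,4,5,8,8a-octahydroazulene-3,4-diol | CC1=CC[C@@]2(C)CC[C@@](O)(C(C)C)[C@@H]2[C@@H](O)C1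
F4 | step 5 | (1S)-3-methyl-1-[(5R)-2-methyl-5-(propan-2-yl)cyclopent-1-en-1-yl]but-3-en-1-ol | CC(=C)C[C@H](O)C1=C(C)CC[C@@H]1C(C)C
F5 | step 7 | (1S,3RS)-3-hydroxy-3-methyl-1-[(5R)-2-methyl-5-(propan-2-yl)cyclopent-1-en-1-yl]pent-4-en-1-yl 2-(acetyloxy)benzoate | C=CC(C)(O)C[C@H](OC(=O)c1ccccc1OC(C)=O)C1=C(C)CC[C@@H]1C(C)C
F6 | step 7 | (3R,3aS,4S,8aR)-3-hydroxy-6,8a-dimethyl-3-(propan-2-yl)-1,2,3,3a,4,5,8,8a-octahydroazulen-4-yl 2-(acetyloxy)benzoate | CC1=CC[C@@]2(C)CC[C@@](O)(C(C)C)[C@@H]2[C@@H](OC(=O)c2ccccc2OC(C)=O)C1
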